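## Structural features

Rifsaliniketal (41) joins two unlike halves through a secondary amide: a 2-amino-1,4-naphthoquinone and a C1–C17 polyketide chain. In the quinone half, ring A carries the two carbonyls (C1, C4) and the nitrogen (C2), and ring B is fully substituted with a carboxyl group (C5), two hydroxyls (C6, C8) and a methyl group between them (C7). The chain begins with a (2Z,4E)-2-methyldienamide (C1–C5), continues with five contiguous centres that alternate methyl and hydroxyl (C6–C10), and ends in a 1,4-dimethyl-2,8-dioxabicyclo[3.2.1]octane in which the oxygens on C11 and C13 are tied to the ketal carbon C16, with C12 carrying the last methyl. The eight stereocentres C6–C13 stand in an unbroken row (6S,7S,8R,9R,10R,11S,12R,13S; 6,7-anti, 7,8-syn, 8,9-anti, 9,10-anti, 10,11-syn, 11,12-anti, 12,13-syn), C16 (S) is fixed by the bicycle, and the C7–C11 segment is locally mirror-symmetric about C9. The fragile groups are the Z trisubstituted alkene conjugated to the amide, the quinone, the C9 hydroxyl (which can add to C5 of any more electrophilic diene precursor) and the ketal, which is acid-labile although it is the thermodynamic form. The real difficulties are the hexasubstituted ring B, with its carboxyl peri to a quinone carbonyl and a regiodefined nitrogen on ring A, and the eight-centre polypropionate attached to a Z,E-diene. The key step exploits the 1,3-dioxygen pattern of ring B (oxygen on C6 and C8, methyl on C7, carboxyl on C5), the mark of a folded β-polycarbonyl chain, so that C5–C6 and C7–C8 can be made by Claisen and Dieckmann condensations from an arylacetate with an ester ortho to it.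

## Logic of the disconnections

41 ⇒ 40. No skeletal bond is cut; the acid, the two phenols and the two chain hydroxyls are masked as one tert-butyl ester, two MOM ethers and two triethylsilyl ethers. All are acid-labile, so one final step releases everything. The demand is an acid treatment that leaves the Z alkene alone and lets the ketal stay in its thermodynamic form.

40 ⇒ 39. The two quinone C=O groups are traced back to aryl methyl ethers. The quinone would not survive base, copper and amide nucleophiles, whereas the dimethoxynaphthalene does. The forward step must oxidise only the para-dimethoxy ring.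

39 ⇒ 38 + 12. The N–C2(aryl) bond is cut. This divides the target into two halves of similar size, each free of the other's sensitive groups. The forward step is a C–N coupling of a primary amide with an aryl bromide that must not isomerise C2=C3.

12 ⇒ 11 ⇒ 6 + 9. After removal of the phenol protection, ring B is cut at C5–C6 and C7–C8. This is the polyketide fold: a benzene with an acetate arm and an ester arm plus a three-carbon acyl donor replaces a hexasubstituted naphthalene ring. The forward step needs C-acylation and ring closure in one flask with excess base, next to an aryl bromide.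

6 ⇒ 5 ⇒ 3 ⇒ 2 ⇒ 1, and 9 ⇒ 7 + 8. The C–Br bond, the CH2–CO2t-Bu bond and the aryl–CH3 bond are cut in turn; the ester O–CH3 bond is a functional-group change. Each group is placed by a directing effect already present in the ring (para to the side chain; lateral to the ester; between carboxylate and methoxy). The forward steps must each be regioselective.

38 ⇒ 36 ⇒ 35 ⇒ 33 + 34, and 33 ⇒ 31 + 32. The C1–N bond, then C2=C3 and C4=C5 are cut. Both alkenes come from carbonyl olefinations of one aldehyde, so no metal-catalysed diene coupling is needed. The forward steps must give 4E and then 2Z, and the aldehyde α-centre C6 must not epimerise.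

31 ⇒ 30 ⇒ 29 ⇒ 27. The C16–O11 and C16–O13 bonds are cut, and the primary terminus goes back to a silyl ether. Because the bicyclic ketal is the thermodynamic form, any 11,13-diol with a C16 ketone equivalent must collapse to it. The forward demand is a global acid unmasking, followed by a way to single out the primary C5 oxygen.

27 ⇒ 26 ⇒ 18 + 25. The C9–H bond (reduction) and C10–C11 (aldol) are cut. The C7–C11 pentad is symmetric about C9, so a C9 ketone flanked by two syn aldol units is the natural precursor and the synthesis becomes convergent. The forward aldol must be syn, 8,10-syn and anti-Felkin; the reduction must be 1,3-anti to the C11 hydroxyl.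

18 ⇒ 17 ⇒ 15 + 16, and 15 ⇒ 14 ⇒ 13. C7–C8 is cut to a symmetrical ketone and an aldehyde whose single centre (C6) comes from the chiral pool. The forward aldol must be syn and anti-Felkin.

25 ⇒ 24 ⇒ 23 ⇒ 22 ⇒ 20 + 21, and 20 ⇒ 19. C12–C13 is cut as an auxiliary-controlled syn aldol. C16 is carried as a dioxolane from the start, so no later oxidation is needed. The forward step must set C12 and C13 absolutely.

## Other disconnections considered

Alternative 1: The cut is at C6–C7 and C9–C10. Forward, 2-methylpropane-1,3-diol A2 and two equivalents of racemic but-3-en-2-yl acetate A3 would react under a chiral cyclometallated iridium catalyst formed from [Ir(cod)Cl]2, one SEGPHOS antipode and 4-chloro-3-nitrobenzoic acid. Each carbinol terminus is dehydrogenated to a transient aldehyde and crotylated anti through a chair transition state, giving the diene diol A1 with C6, C7, C9 and C10 set and C8 thereby defined. In its favour: one catalytic step from commodity chemicals, no protecting groups and no stoichiometric chiral reagent. Against it here: A1 has two like vinyl ends and two hydroxyls related by pseudo-symmetry, whereas the target's chain ends are unlike, so desymmetrisation steps follow. C12–C17 would still have to be added, and an anti aldol with an ethyl ketone that has two enolisable methylene groups raises a regiochemical problem. Compared with the chosen plan: it addresses the chain and not ring B, so it could replace steps 8–11, 17 and 18 but not the key step. Mechanistically it is reagent-controlled catalysis against substrate-controlled aldol chemistry. For the five centres C6–C10 it is clearly the better in step economy (one step against six); over the whole chain the advantage shrinks once the termini are differentiated.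

Alternative 2: The cut is at C2=C3. Forward, aldehyde 31 would be allylated, the new C5 alcohol esterified to the methacrylate A5, and (H2IMes)(PCy3)Cl2Ru=CHPh (second-generation Grubbs catalyst) would close the six-membered lactone A4. Base would then open A4 by vinylogous E1cB elimination to the (2Z,4E)-acid 36. In its favour: the ring enforces the Z geometry completely, the C5 configuration is irrelevant, and the 4E bond comes from the elimination. Against it here: metathesis onto a 1,1-disubstituted methacrylate is slow, and strong base is needed next to the C6 centre. Compared with the chosen plan: it again concerns the chain and leaves the naphthalene to other chemistry. It takes four steps from 31 to 36 against three (steps 22–24). On Z-selectivity it is the better (structural against kinetic control); on step count the chosen sequence is one step shorter; the two are equal in protecting-group demand.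

Alternative 3: The cut is at C1–C2 and C1–N. Forward, zerovalent palladium (from Pd(OAc)2 and Xantphos) would insert into the C–I bond of the (2Z,4E)-2-iododiene A7, carbon monoxide A9 would insert, and the aminonaphthalene A8 would capture the acylpalladium to give A6. In its favour: a three-component union that needs neither the acid nor the primary amide, and that tolerates the free 7,9-diol. Against it here: A7 needs a Z-selective iodo-olefination of an enal whose free C9 hydroxyl can add to C5. A8 costs an amination of 12, and the acylpalladium of a Z-enoyl unit can isomerise before capture by a hindered aniline. Compared with the chosen plan: both use the same naphthalene from the key step, so this competes only with steps 23–26. Mechanistically the polarity of the union is reversed: the arene is the nitrogen nucleophile and the chain the acyl electrophile, under palladium instead of copper. Counting from enal 33, iodo-olefination, amination of 12 and carbonylation stand against four steps, so it is one step shorter if the amination is a single operation and equal if it runs through an imine. On convergence it is the better, since three components meet in the last bond-forming event. The chosen sequence is the safer in geometry control, since each of its steps is an established reaction type for this substrate class.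

Key step: step 6

Remarks on the chemistry (one line each):
- Chain atoms carry the numbers C1–C17 of 41 (C1 amide carbon, C16 ketal carbon, C17 its methyl); drawn as a zigzag with C5 at the left and C6 as an upward vertex, the substituents are 6-Me back, 7-O front, 8-Me front, 9-O back, 10-Me front, 11-O front, 12-Me back, 13-O back.
- Abbreviations: TBS = tert-butyldimethylsilyl, TES = triethylsilyl, MOM = methoxymethyl, Bic = (1S,3R,4R,5S)-1,4-dimethyl-2,8-dioxabicyclo[3.2.1]octan-3-yl; for 26–28 and 30–40 the chain centres have the spatial arrangement of 41 (CIP letters can change with the protecting groups; the SMILES are decisive).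
- Locants: in naphthalene-1-carboxylate numbering the bromine of 11 stands on C6, next to the C5 methoxy group; a bromine on C7 would place the nitrogen on the wrong quinone carbon.
- Bromine is introduced at the benzene stage (compound 6) because only there is the position para to the side chain distinguished; the C–Br bond is protected in the key step by complete enolisation at −78 °C.
- Assumption: 13, 19, 21, 32 and 34 are purchasable, as is the enantiomer of 21 that one fallback uses.

## Steps

Step 1
Reactants: 1 2,5-dimethoxybenzoic acid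
Product: 2 3,6-dimethoxy-2-methylbenzoic acid
Conditions: s-BuLi (2.2 equiv), TMEDA, THF, −78 °C; MeI, −78 °C → rt; aq. HCl
Reagents that add atoms: iodomethane, CI
Why: Directed ortho-metalation: the lithium carboxylate and the C5 methoxy group both direct to C6, the only position ortho to both, and the aryllithium is methylated by SN2 attack on MeI.

Step 2
Reactants: 2 3,6-dimethoxy-2-methylbenzoic acid
Product: 3 methyl 3,6-dimethoxy-2-methylbenzoate
Conditions: MeI, K2CO3, DMF, rt
Reagents that add atoms: iodomethane, CI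
Why: SN2 O-alkylation of the carboxylate, chosen because the 2,6-disubstituted acid is too hindered for esterification through a tetrahedral intermediate.

Step 3
Reactants: 3 methyl 3,6-dimethoxy-2-methylbenzoate; 4 di-tert-butyl dicarbonate
Product: 5 methyl 2-(2-tert-butoxy-2-oxoethyl)-3,6-dimethoxybenzoate
Conditions: LiN(i-Pr)2 (2.2 equiv), THF, −78 °C; 4, −78 °C; aq. NH4Cl
Reagents that add atoms: none
Why: Lateral lithiation of the ortho-toluate (the benzylic anion is stabilised by the ester) and C-acylation by the dicarbonate; the second equivalent of base holds the more acidic arylacetate as its enolate, so it is not acylated twice.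

Step 4
Reactants: 5 methyl 2-(2-tert-butoxy-2-oxoethyl)-3,6-dimethoxybenzoate
Product: 6 methyl 3-bromo-6-(2-tert-butoxy-2-oxoethyl)-2,5-dimethoxybenzoate
Conditions: NBS, MeCN, 0 °C → rt, dark
Reagents that add atoms: N-bromosuccinimide, O=C1CCC(=O)N1Br
Why: Electrophilic aromatic bromination; both free positions are ortho to a methoxy group, but the one para to the alkyl arm and meta to the ester is the more electron-rich, and ionic conditions spare the benzylic CH2.

Step 5
Reactants: 7 propanoyl chloride; 8 imidazole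
Product: 9 1-propanoylimidazole
Conditions: 8 (2 equiv), THF, 0 °C → rt; filtration
Reagents that add atoms: none
Why: N-acylation of imidazole by the acid chloride; the second equivalent of imidazole takes up the HCl.

Step 6
Reactants: 6 methyl 3-bromo-6-(2-tert-butoxy-2-oxoethyl)-2,5-dimethoxybenzoate; 9 1-propanoylimidazole
Product: 11 tert-butyl 6-bromo-2,4-dihydroxy-5,8-dimethoxy-3-methylnaphthalene-1-carboxylate, via Claisen keto diester 10 (not isolated)
Conditions: LiN(i-Pr)2 (3.5 equiv), THF, −78 °C; 9 (1.2 equiv), −78 → 0 °C; aq. NH4Cl, then dilute HCl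
Reagents that add atoms: none
Why: The amide base first forms the ester enolate at the benzylic carbon (C5), which attacks the acyl carbon of 9 and expels imidazolide (crossed Claisen condensation, C5–C6 bond) to give 10, at once deprotonated to its chelated enolate. A further equivalent of base removes a proton from the propanoyl CH2 (C7), and this terminal carbanion of the β-keto ester dianion adds to the ortho methyl ester (C7–C8 bond) with loss of methoxide, a Dieckmann condensation that closes ring B in the 6-exo-trig mode. Two enolisations of the resulting diketo ester give the aromatic 2,4-diol, which is the driving force and makes the sequence irreversible. The closest known reaction type is the C-acylation of homophthalate diester enolates followed by Dieckmann closure and aromatisation to 1,3-dihydroxynaphthalenes. No stereocentre is formed. The selectivity needed is C- over O-acylation and a single site of ring closure: the acyl imidazole is a mild acyl donor that cannot acylate again once the product is an enolate, and only C7 can reach the methyl ester through a six-membered transition state, since C5 would give a four-membered ring and the tert-butyl ester is hindered and sits on the wrong carbon. Full enolisation at −78 °C before warming protects the aryl bromide from ring metalation.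

Step 7
Reactants: 11 tert-butyl 6-bromo-2,4-dihydroxy-5,8-dimethoxy-3-methylnaphthalene-1-carboxylate
Product: 12 tert-butyl 6-bromo-5,8-dimethoxy-2,4-bis(methoxymethoxy)-3-methylnaphthalene-1-carboxylate
Conditions: NaH, DMF, 0 °C; MOMCl, 0 °C → rt
Reagents that add atoms: chloromethyl methyl ether, COCCl
Why: Williamson-type O-alkylation of the two sodium naphthoxides; the acetals remove the acidic, oxidisable phenols before the copper and cerium steps and fall to the same acid as the tert-butyl ester.

Step 8
Reactants: 13 methyl (S)-3-hydroxy-2-methylpropanoate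
Product: 14 methyl (S)-3-[(tert-butyldimethylsilyl)oxy]-2-methylpropanoate
Conditions: TBSCl, imidazole, DMF, rt
Reagents that add atoms: tert-butyldimethylsilyl chloride, CC(C)(C)[Si](C)(C)Cl
Why: Silylation of the primary alcohol via the N-silylimidazolium species; the chiral-pool centre becomes C6 and is not touched.

Step 9
Reactants: 14 methyl (S)-3-[(tert-butyldimethylsilyl)oxy]-2-methylpropanoate
Product: 15 (S)-3-[(tert-butyldimethylsilyl)oxy]-2-methylpropanal
Conditions: i-Bu2AlH (1.05 equiv), CH2Cl2, −78 °C; MeOH, then aq. potassium sodium tartrate; used crude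
Reagents that add atoms: none
Why: Partial reduction of the ester: the aluminium hemiacetal is stable at −78 °C and releases the aldehyde only on work-up; immediate use avoids epimerisation of the α-centre.

Step 10
Reactants: 15 (S)-3-[(tert-butyldimethylsilyl)oxy]-2-methylpropanal; 16 pentan-3-one
Product: 17 (4R,5S,6S)-7-[(tert-butyldimethylsilyl)oxy]-5-hydroxy-4,6-dimethylheptan-3-one
Conditions: 16, n-Bu2BOTf, i-Pr2NEt, CH2Cl2, −78 °C; 15, −78 → 0 °C; pH 7 buffer, MeOH, H2O2
Reagents that add atoms: none
Why: Boron aldol reaction: the Z enolate of the symmetrical ketone reacts through a chair Zimmerman–Traxler transition state to give the 7,8-syn adduct. The α-methyl aldehyde should be attacked on its anti-Felkin face, because the Felkin arrangement suffers a syn-pentane contact between the enolate methyl and the aldehyde α-substituent, which sets C7 anti to C6.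

Step 11
Reactants: 17 (4R,5S,6S)-7-[(tert-butyldimethylsilyl)oxy]-5-hydroxy-4,6-dimethylheptan-3-one
Product: 18 (4R,5S,6S)-7-[(tert-butyldimethylsilyl)oxy]-4,6-dimethyl-5-[(triethylsilyl)oxy]heptan-3-one
Conditions: TESOTf, 2,6-lutidine, CH2Cl2, −78 °C
Reagents that add atoms: triethylsilyl trifluoromethanesulfonate, CC[Si](CC)(CC)OS(=O)(=O)C(F)(F)F
Why: Silylation at low temperature with a hindered base avoids retro-aldol cleavage; the ether blocks the C7 hydroxyl during the second enolisation.

Step 12
Reactants: 19 ethyl 3-(2-methyl-1,3-dioxolan-2-yl)propanoate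
Product: 20 3-(2-methyl-1,3-dioxolan-2-yl)propanal
Conditions: i-Bu2AlH (1.05 equiv), CH2Cl2, −78 °C; MeOH, then aq. potassium sodium tartrate
Reagents that add atoms: none
Why: Partial ester reduction as in step 9; the dioxolane is inert to the hydride and carries C16 at the ketone oxidation level.

Step 13
Reactants: 20 3-(2-methyl-1,3-dioxolan-2-yl)propanal; 21 (R)-4-benzyl-3-propanoyl-1,3-oxazolidin-2-one
Product: 22 (R)-4-benzyl-3-[(2R,3S)-3-hydroxy-2-methyl-5-(2-methyl-1,3-dioxolan-2-yl)pentanoyl]-1,3-oxazolidin-2-one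
Conditions: 21, n-Bu2BOTf, i-Pr2NEt, CH2Cl2, 0 °C; 20, −78 → 0 °C; pH 7 buffer, MeOH, H2O2
Reagents that add atoms: none
Why: Evans syn aldol reaction: the Z boron enolate reacts through a chair transition state with the auxiliary carbonyl turned away from the enolate oxygen, so the benzyl group shields one face and sets C12 and C13 (12,13-syn) absolutely; the (R)-auxiliary gives the (2R,3S) adduct.

Step 14
Reactants: 22 (R)-4-benzyl-3-[(2R,3S)-3-hydroxy-2-methyl-5-(2-methyl-1,3-dioxolan-2-yl)pentanoyl]-1,3-oxazolidin-2-one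
Product: 23 (R)-4-benzyl-3-[(2R,3S)-2-methyl-5-(2-methyl-1,3-dioxolan-2-yl)-3-[(triethylsilyl)oxy]pentanoyl]-1,3-oxazolidin-2-one
Conditions: TESOTf, 2,6-lutidine, CH2Cl2, −78 → 0 °C
Reagents that add atoms: triethylsilyl trifluoromethanesulfonate, CC[Si](CC)(CC)OS(=O)(=O)C(F)(F)F
Why: Silyl protection of the C13 hydroxyl prevents retro-aldol and lactol formation in the next two steps; the ether is chosen to fall in the later acid step.

Step 15
Reactants: 23 (R)-4-benzyl-3-[(2R,3S)-2-methyl-5-(2-methyl-1,3-dioxolan-2-yl)-3-[(triethylsilyl)oxy]pentanoyl]-1,3-oxazolidin-2-one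
Product: 24 (2S,3S)-2-methyl-5-(2-methyl-1,3-dioxolan-2-yl)-3-[(triethylsilyl)oxy]pentan-1-ol
Conditions: LiBH4, MeOH (1 equiv), THF, 0 °C
Reagents that add atoms: none
Why: Reductive cleavage of the imide at the exocyclic carbonyl, which releases the auxiliary; the α-centre is not enolised, and the change of CIP letter at C2 is only a change of priorities.

Step 16
Reactants: 24 (2S,3S)-2-methyl-5-(2-methyl-1,3-dioxolan-2-yl)-3-[(triethylsilyl)oxy]pentan-1-ol
Product: 25 (2R,3S)-2-methyl-5-(2-methyl-1,3-dioxolan-2-yl)-3-[(triethylsilyl)oxy]pentanal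
Conditions: Dess–Martin periodinane, NaHCO3, CH2Cl2, 0 °C → rt
Reagents that add atoms: none
Why: Dess–Martin oxidation under buffered, non-basic conditions gives the α-chiral aldehyde without epimerisation or loss of the silyl ether.

Step 17
Reactants: 18 (4R,5S,6S)-7-[(tert-butyldimethylsilyl)oxy]-4,6-dimethyl-5-[(triethylsilyl)oxy]heptan-3-one; 25 (2R,3S)-2-methyl-5-(2-methyl-1,3-dioxolan-2-yl)-3-[(triethylsilyl)oxy]pentanal
Product: 26 1-[(tert-butyldimethylsilyl)oxy]-7-hydroxy-2,4,6,8-tetramethyl-11-(2-methyl-1,3-dioxolan-2-yl)-3,9-bis[(triethylsilyl)oxy]undecan-5-one (C9 ketone and C11 hydroxyl in chain numbering)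
Conditions: 18, TiCl4, i-Pr2NEt, CH2Cl2, −78 °C; 25, −78 °C; aq. NH4Cl
Reagents that add atoms: none
Why: Titanium-enolate aldol reaction: enolisation on the less hindered ethyl side gives the Z chlorotitanium enolate, which adds through a closed transition state to give the 10,11-syn adduct. The C8 centre directs the enolate face to give 8,10-syn, and the Z enolate takes 25 on its anti-Felkin face (11,12-anti), so both elements reinforce each other.

Step 18
Reactants: 26 1-[(tert-butyldimethylsilyl)oxy]-7-hydroxy-2,4,6,8-tetramethyl-11-(2-methyl-1,3-dioxolan-2-yl)-3,9-bis[(triethylsilyl)oxy]undecan-5-one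
Product: 27 1-[(tert-butyldimethylsilyl)oxy]-2,4,6,8-tetramethyl-11-(2-methyl-1,3-dioxolan-2-yl)-3,9-bis[(triethylsilyl)oxy]undecane-5,7-diol
Conditions: Me4NBH(OAc)3, MeCN/AcOH, −30 → −20 °C
Reagents that add atoms: none
Why: Evans–Saksena reduction: the C11 hydroxyl exchanges an acetate on boron and hydride is delivered intramolecularly through a chair transition state, which sets C9 1,3-anti to C11. Partial loss of a triethylsilyl group here would be harmless, since the next step removes them all.

Step 19
Reactants: 27 1-[(tert-butyldimethylsilyl)oxy]-2,4,6,8-tetramethyl-11-(2-methyl-1,3-dioxolan-2-yl)-3,9-bis[(triethylsilyl)oxy]undecane-5,7-diol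
Product: 29 (2S,3S,4R,5R,6R)-6-[(1S,3S,4R,5S)-1,4-dimethyl-2,8-dioxabicyclo[3.2.1]octan-3-yl]-2,4-dimethylheptane-1,3,5-triol, via desilylated pentaol 28 (not isolated)
Conditions: camphorsulfonic acid (0.2 equiv), MeOH/CH2Cl2, 0 °C → rt
Reagents that add atoms: none
Why: Acid-catalysed methanolysis removes the three silyl ethers, and the dioxolane exchanges with the C13 and C11 hydroxyls (five-membered ring first, then the six-membered one) to give the bicyclic ketal, the thermodynamic form. C16 needs no control because the bridge allows only one configuration, and ketals that engage O9 or O7 would need seven-membered or larger rings.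

Step 20
Reactants: 29 (2S,3S,4R,5R,6R)-6-[(1S,3S,4R,5S)-1,4-dimethyl-2,8-dioxabicyclo[3.2.1]octan-3-yl]-2,4-dimethylheptane-1,3,5-triol
Product: 30 6-Bic-2,4-dimethyl-1,3,5-tris[(triethylsilyl)oxy]heptane
Conditions: TESOTf (3.5 equiv), 2,6-lutidine, CH2Cl2, −78 → 0 °C
Reagents that add atoms: triethylsilyl trifluoromethanesulfonate, CC[Si](CC)(CC)OS(=O)(=O)C(F)(F)F
Why: Exhaustive silylation; covering the C9 hydroxyl is essential because it would otherwise add to C5 of the enal made in step 22.

Step 21
Reactants: 30 6-Bic-2,4-dimethyl-1,3,5-tris[(triethylsilyl)oxy]heptane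
Product: 31 6-Bic-2,4-dimethyl-3,5-bis[(triethylsilyl)oxy]heptanal
Conditions: (COCl)2, DMSO, CH2Cl2, −78 → −30 °C; Et3N, −78 → 0 °C
Reagents that add atoms: none
Why: Swern oxidation applied directly to the primary triethylsilyl ether: chlorodimethylsulfonium chloride attacks the least hindered silyl ether oxygen, chlorotriethylsilane is lost and the alkoxysulfonium ylide collapses to the aldehyde. The two secondary ethers are too hindered to react at this temperature, and the C6 centre is exposed to base only briefly and cold.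

Step 22
Reactants: 31 6-Bic-2,4-dimethyl-3,5-bis[(triethylsilyl)oxy]heptanal; 32 (triphenylphosphoranylidene)acetaldehyde
Product: 33 (E)-8-Bic-4,6-dimethyl-5,7-bis[(triethylsilyl)oxy]non-2-enal
Conditions: toluene, 80 °C
Reagents that add atoms: none
Why: Wittig olefination with a stabilised ylide, whose reversible addition leads to the E alkene (C4=C5); the ylide is non-basic, so C6 should keep its configuration.

Step 23
Reactants: 33 (E)-8-Bic-4,6-dimethyl-5,7-bis[(triethylsilyl)oxy]non-2-enal; 34 ethyl 2-[bis(2,2,2-trifluoroethoxy)phosphoryl]propanoate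
Product: 35 ethyl (2Z,4E)-10-Bic-2,6,8-trimethyl-7,9-bis[(triethylsilyl)oxy]undeca-2,4-dienoate
Conditions: 34, KN(SiMe3)2, 18-crown-6, THF, −78 °C; 33, −78 °C
Reagents that add atoms: none
Why: Still–Gennari olefination: with the electron-poor phosphonate and a dissociated potassium ion, elimination from the kinetically formed adduct is faster than its reversal, which gives the Z trisubstituted alkene (C2=C3); the 4E bond is not involved.

Step 24
Reactants: 35 ethyl (2Z,4E)-10-Bic-2,6,8-trimethyl-7,9-bis[(triethylsilyl)oxy]undeca-2,4-dienoate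
Product: 36 (2Z,4E)-10-Bic-2,6,8-trimethyl-7,9-bis[(triethylsilyl)oxy]undeca-2,4-dienoic acid
Conditions: LiOH, THF/MeOH/H2O, rt → 40 °C; dilute HCl to pH 4 at 0 °C
Reagents that add atoms: lithium hydroxide, [Li+].[OH-]
Why: Saponification by acyl–oxygen cleavage; hindered secondary silyl ethers and the ketal tolerate hydroxide, which is also too weak a base to deprotonate C6–H, so the Z bond and the C6 centre are not at risk.

Step 25
Reactants: 36 (2Z,4E)-10-Bic-2,6,8-trimethyl-7,9-bis[(triethylsilyl)oxy]undeca-2,4-dienoic acid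
Product: 38 (2Z,4E)-10-Bic-2,6,8-trimethyl-7,9-bis[(triethylsilyl)oxy]undeca-2,4-dienamide, via acyl imidazole 37 (not isolated)
Conditions: 1,1'-carbonyldiimidazole, THF, rt; NH3 (7 M in MeOH), 0 °C → rt
Reagents that add atoms: ammonia, N
Why: Activation as the acyl imidazole (with loss of CO2 and imidazole) followed by ammonolysis; the conditions are neutral to weakly basic, so the Z geometry and the silyl ethers persist, and the acyl imidazole has only one electrophilic carbonyl.

Step 26
Reactants: 38 (2Z,4E)-10-Bic-2,6,8-trimethyl-7,9-bis[(triethylsilyl)oxy]undeca-2,4-dienamide; 12 tert-butyl 6-bromo-5,8-dimethoxy-2,4-bis(methoxymethoxy)-3-methylnaphthalene-1-carboxylate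
Product: 39 tert-butyl 6-{[(2Z,4E)-10-Bic-2,6,8-trimethyl-7,9-bis[(triethylsilyl)oxy]undeca-2,4-dienoyl]amino}-5,8-dimethoxy-2,4-bis(methoxymethoxy)-3-methylnaphthalene-1-carboxylate
Conditions: CuI (20 mol %), trans-N,N'-dimethylcyclohexane-1,2-diamine (40 mol %), K2CO3, toluene, 110 °C
Reagents that add atoms: none
Why: Goldberg amidation: the diamine-ligated amidate of monovalent copper activates the aryl bromide and the C–N bond forms by reductive elimination. Primary amides are the best substrates for this coupling, and the carbonate base in toluene leaves the ester, acetals, silyl ethers and ketal alone.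

Step 27
Reactants: 39 tert-butyl 6-{[(2Z,4E)-10-Bic-2,6,8-trimethyl-7,9-bis[(triethylsilyl)oxy]undeca-2,4-dienoyl]amino}-5,8-dimethoxy-2,4-bis(methoxymethoxy)-3-methylnaphthalene-1-carboxylate
Product: 40 tert-butyl 6-{[(2Z,4E)-10-Bic-2,6,8-trimethyl-7,9-bis[(triethylsilyl)oxy]undeca-2,4-dienoyl]amino}-2,4-bis(methoxymethoxy)-3-methyl-5,8-dioxo-5,8-dihydronaphthalene-1-carboxylate
Conditions: (NH4)2Ce(NO3)6 (2.5 equiv), MeCN/H2O, 0 °C, short reaction time
Reagents that add atoms: water, O
Why: Oxidative demethylation: two one-electron oxidations by tetravalent cerium of the amido-dimethoxy ring, addition of water at the methoxy-bearing carbons and loss of methanol give the para-quinone. Ring B cannot follow, since its oxygens are meta to each other and capped, and any silyl ether lost in the acidic medium would be removed in the next step anyway.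

Step 28
Reactants: 40 tert-butyl 6-{[(2Z,4E)-10-Bic-2,6,8-trimethyl-7,9-bis[(triethylsilyl)oxy]undeca-2,4-dienoyl]amino}-2,4-bis(methoxymethoxy)-3-methyl-5,8-dioxo-5,8-dihydronaphthalene-1-carboxylate
Product: 41 rifsaliniketal
Conditions: CF3CO2H/CH2Cl2/H2O, 0 °C → rt
Reagents that add atoms: none
Why: Acidolysis: the tert-butyl ester loses isobutene, and the two MOM acetals and two silyl ethers are hydrolysed. The bicyclic ketal is the thermodynamic form and closes again if it opens, and no base is present that could isomerise the dienamide or attack the quinone.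

## Compound list

1 | 2,5-dimethoxybenzoic acid | COc1ccc(OC)c(C(=O)O)c1 | starting material
2 | 3,6-dimethoxy-2-methylbenzoic acid | Cc1c(OC)ccc(OC)c1C(=O)O | intermediate
3 | methyl 3,6-dimethoxy-2-methylbenzoate | Cc1c(OC)ccc(OC)c1C(=O)OC | intermediate
4 | di-tert-butyl dicarbonate | CC(C)(C)OC(=O)OC(=O)OC(C)(C)C | starting material
5 | methyl 2-(2-tert-butoxy-2-oxoethyl)-3,6-dimethoxybenzoate | COC(=O)c1c(CC(=O)OC(C)(C)C)c(OC)ccc1OC | intermediate
6 | methyl 3-bromo-6-(2-tert-butoxy-2-oxoethyl)-2,5-dimethoxybenzoate | COC(=O)c1c(CC(=O)OC(C)(C)C)c(OC)cc(Br)c1OC | intermediate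
7 | propanoyl chloride | CCC(Cl)=O | starting material
8 | imidazole | c1c[nH]cn1 | starting material
9 | 1-propanoylimidazole | CCC(=O)n1ccnc1 | intermediate
10 | methyl 3-bromo-6-(1-tert-butoxy-1,3-dioxopentan-2-yl)-2,5-dimethoxybenzoate | COC(=O)c1c(C(C(=O)CC)C(=O)OC(C)(C)C)c(OC)cc(Br)c1OC | intermediate (not isolated)
11 | tert-butyl 6-bromo-2,4-dihydroxy-5,8-dimethoxy-3-methylnaphthalene-1-carboxylate | COc1cc(Br)c(OC)c2c(O)c(C)c(O)c(C(=O)OC(C)(C)C)c12 | intermediate
12 | tert-butyl 6-bromo-5,8-dimethoxy-2,4-bis(methoxymethoxy)-3-methylnaphthalene-1-carboxylate | COCOc1c(C)c(OCOC)c2c(OC)c(Br)cc(OC)c2c1C(=O)OC(C)(C)C | intermediate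
13 | methyl (S)-3-hydroxy-2-methylpropanoate | OC[C@H](C)C(=O)OC | starting material
14 | methyl (S)-3-[(tert-butyldimethylsilyl)oxy]-2-methylpropanoate | CC(C)(C)[Si](C)(C)OC[C@H](C)C(=O)OC | intermediate
15 | (S)-3-[(tert-butyldimethylsilyl)oxy]-2-methylpropanal | CC(C)(C)[Si](C)(C)OC[C@H](C)C=O | intermediate
16 | pentan-3-one | CCC(=O)CC | starting material
17 | (4R,5S,6S)-7-[(tert-butyldimethylsilyl)oxy]-5-hydroxy-4,6-dimethylheptan-3-one | CC(C)(C)[Si](C)(C)OC[C@H](C)[C@H](O)[C@@H](C)C(=O)CC | intermediate
18 | (4R,5S,6S)-7-[(tert-butyldimethylsilyl)oxy]-4,6-dimethyl-5-[(triethylsilyl)oxy]heptan-3-one | CC(C)(C)[Si](C)(C)OC[C@H](C)[C@H](O[Si](CC)(CC)CC)[C@@H](C)C(=O)CC | intermediate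
19 | ethyl 3-(2-methyl-1,3-dioxolan-2-yl)propanoate | CCOC(=O)CCC1(C)OCCO1 | starting material
20 | 3-(2-methyl-1,3-dioxolan-2-yl)propanal | O=CCCC1(C)OCCO1 | intermediate
21 | (R)-4-benzyl-3-propanoyl-1,3-oxazolidin-2-one | CCC(=O)N1[C@H](Cc2ccccc2)COC1=O | starting material
22 | (R)-4-benzyl-3-[(2R,3S)-3-hydroxy-2-methyl-5-(2-methyl-1,3-dioxolan-2-yl)pentanoyl]-1,3-oxazolidin-2-one | O=C1OC[C@@H](Cc2ccccc2)N1C(=O)[C@H](C)[C@@H](O)CCC1(C)OCCO1 | intermediate
23 | (R)-4-benzyl-3-[(2R,3S)-2-methyl-5-(2-methyl-1,3-dioxolan-2-yl)-3-[(triethylsilyl)oxy]pentanoyl]-1,3-oxazolidin-2-one | O=C1OC[C@@H](Cc2ccccc2)N1C(=O)[C@H](C)[C@@H](O[Si](CC)(CC)CC)CCC1(C)OCCO1 | intermediate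
24 | (2S,3S)-2-methyl-5-(2-methyl-1,3-dioxolan-2-yl)-3-[(triethylsilyl)oxy]pentan-1-ol | OC[C@H](C)[C@@H](O[Si](CC)(CC)CC)CCC1(C)OCCO1 | intermediate
25 | (2R,3S)-2-methyl-5-(2-methyl-1,3-dioxolan-2-yl)-3-[(triethylsilyl)oxy]pentanal | O=C[C@H](C)[C@@H](O[Si](CC)(CC)CC)CCC1(C)OCCO1 | intermediate
26 | 1-[(tert-butyldimethylsilyl)oxy]-7-hydroxy-2,4,6,8-tetramethyl-11-(2-methyl-1,3-dioxolan-2-yl)-3,9-bis[(triethylsilyl)oxy]undecan-5-one (chain C5–C15 with the C16 dioxolane; centres as in 41) | CC(C)(C)[Si](C)(C)OC[C@H](C)[C@H](O[Si](CC)(CC)CC)[C@@H](C)C(=O)[C@@H](C)[C@H](O)[C@H](C)[C@@H](O[Si](CC)(CC)CC)CCC1(C)OCCO1 | intermediate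
27 | 1-[(tert-butyldimethylsilyl)oxy]-2,4,6,8-tetramethyl-11-(2-methyl-1,3-dioxolan-2-yl)-3,9-bis[(triethylsilyl)oxy]undecane-5,7-diol (centres as in 41) | CC(C)(C)[Si](C)(C)OC[C@H](C)[C@H](O[Si](CC)(CC)CC)[C@@H](C)[C@@H](O)[C@@H](C)[C@H](O)[C@H](C)[C@@H](O[Si](CC)(CC)CC)CCC1(C)OCCO1 | intermediate
28 | 2,4,6,8-tetramethyl-11-(2-methyl-1,3-dioxolan-2-yl)undecane-1,3,5,7,9-pentaol (centres as in 41) | OC[C@H](C)[C@H](O)[C@@H](C)[C@@H](O)[C@@H](C)[C@H](O)[C@H](C)[C@@H](O)CCC1(C)OCCO1 | intermediate (not isolated)
29 | (2S,3S,4R,5R,6R)-6-[(1S,3S,4R,5S)-1,4-dimethyl-2,8-dioxabicyclo[3.2.1]octan-3-yl]-2,4-dimethylheptane-1,3,5-triol | OC[C@H](C)[C@H](O)[C@@H](C)[C@@H](O)[C@@H](C)[C@@H]1O[C@@]2(C)CC[C@H](O2)[C@H]1C | intermediate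
30 | 6-[(1S,3R,4R,5S)-1,4-dimethyl-2,8-dioxabicyclo[3.2.1]octan-3-yl]-2,4-dimethyl-1,3,5-tris[(triethylsilyl)oxy]heptane (centres as in 41) | CC[Si](CC)(CC)OC[C@H](C)[C@H](O[Si](CC)(CC)CC)[C@@H](C)[C@@H](O[Si](CC)(CC)CC)[C@@H](C)[C@@H]1O[C@@]2(C)CC[C@H](O2)[C@H]1C | intermediate
31 | 6-[(1S,3R,4R,5S)-1,4-dimethyl-2,8-dioxabicyclo[3.2.1]octan-3-yl]-2,4-dimethyl-3,5-bis[(triethylsilyl)oxy]heptanal (centres as in 41) | O=C[C@H](C)[C@H](O[Si](CC)(CC)CC)[C@@H](C)[C@@H](O[Si](CC)(CC)CC)[C@@H](C)[C@@H]1O[C@@]2(C)CC[C@H](O2)[C@H]1C | intermediate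
32 | (triphenylphosphoranylidene)acetaldehyde | O=CC=P(c1ccccc1)(c1ccccc1)c1ccccc1 | starting material
33 | (E)-8-[(1S,3R,4R,5S)-1,4-dimethyl-2,8-dioxabicyclo[3.2.1]octan-3-yl]-4,6-dimethyl-5,7-bis[(triethylsilyl)oxy]non-2-enal (centres as in 41) | O=C/C=C/[C@H](C)[C@H](O[Si](CC)(CC)CC)[C@@H](C)[C@@H](O[Si](CC)(CC)CC)[C@@H](C)[C@@H]1O[C@@]2(C)CC[C@H](O2)[C@H]1C | intermediate
34 | ethyl 2-[bis(2,2,2-trifluoroethoxy)phosphoryl]propanoate | CCOC(=O)C(C)P(=O)(OCC(F)(F)F)OCC(F)(F)F | starting material
35 | ethyl (2Z,4E)-10-[(1S,3R,4R,5S)-1,4-dimethyl-2,8-dioxabicyclo[3.2.1]octan-3-yl]-2,6,8-trimethyl-7,9-bis[(triethylsilyl)oxy]undeca-2,4-dienoate (centres as in 41) | C/C(=C/C=C/[C@H](C)[C@H](O[Si](CC)(CC)CC)[C@@H](C)[C@@H](O[Si](CC)(CC)CC)[C@@H](C)[C@@H]1O[C@@]2(C)CC[C@H](O2)[C@H]1C)C(=O)OCC | intermediate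
36 | (2Z,4E)-10-[(1S,3R,4R,5S)-1,4-dimethyl-2,8-dioxabicyclo[3.2.1]octan-3-yl]-2,6,8-trimethyl-7,9-bis[(triethylsilyl)oxy]undeca-2,4-dienoic acid (centres as in 41) | C/C(=C/C=C/[C@H](C)[C@H](O[Si](CC)(CC)CC)[C@@H](C)[C@@H](O[Si](CC)(CC)CC)[C@@H](C)[C@@H]1O[C@@]2(C)CC[C@H](O2)[C@H]1C)C(=O)O | intermediate
37 | 1-[(2Z,4E)-10-[(1S,3R,4R,5S)-1,4-dimethyl-2,8-dioxabicyclo[3.2.1]octan-3-yl]-2,6,8-trimethyl-7,9-bis[(triethylsilyl)oxy]undeca-2,4-dienoyl]imidazole (centres as in 41) | C/C(=C/C=C/[C@H](C)[C@H](O[Si](CC)(CC)CC)[C@@H](C)[C@@H](O[Si](CC)(CC)CC)[C@@H](C)[C@@H]1O[C@@]2(C)CC[C@H](O2)[C@H]1C)C(=O)n1ccnc1 | intermediate (not isolated)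
38 | (2Z,4E)-10-[(1S,3R,4R,5S)-1,4-dimethyl-2,8-dioxabicyclo[3.2.1]octan-3-yl]-2,6,8-trimethyl-7,9-bis[(triethylsilyl)oxy]undeca-2,4-dienamide (centres as in 41) | C/C(=C/C=C/[C@H](C)[C@H](O[Si](CC)(CC)CC)[C@@H](C)[C@@H](O[Si](CC)(CC)CC)[C@@H](C)[C@@H]1O[C@@]2(C)CC[C@H](O2)[C@H]1C)C(N)=O | intermediate
39 | tert-butyl 6-{[(2Z,4E)-10-[(1S,3R,4R,5S)-1,4-dimethyl-2,8-dioxabicyclo[3.2.1]octan-3-yl]-2,6,8-trimethyl-7,9-bis[(triethylsilyl)oxy]undeca-2,4-dienoyl]amino}-5,8-dimethoxy-2,4-bis(methoxymethoxy)-3-methylnaphthalene-1-carboxylate (centres as in 41) | C/C(=C/C=C/[C@H](C)[C@H](O[Si](CC)(CC)CC)[C@@H](C)[C@@H](O[Si](CC)(CC)CC)[C@@H](C)[C@@H]1O[C@@]2(C)CC[C@H](O2)[C@H]1C)C(=O)Nc1cc(OC)c2c(C(=O)OC(C)(C)C)c(OCOC)c(C)c(OCOC)c2c1OC | intermediate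
40 | tert-butyl 6-{[(2Z,4E)-10-[(1S,3R,4R,5S)-1,4-dimethyl-2,8-dioxabicyclo[3.2.1]octan-3-yl]-2,6,8-trimethyl-7,9-bis[(triethylsilyl)oxy]undeca-2,4-dienoyl]amino}-2,4-bis(methoxymethoxy)-3-methyl-5,8-dioxo-5,8-dihydronaphthalene-1-carboxylate (centres as in 41) | C/C(=C/C=C/[C@H](C)[C@H](O[Si](CC)(CC)CC)[C@@H](C)[C@@H](O[Si](CC)(CC)CC)[C@@H](C)[C@@H]1O[C@@]2(C)CC[C@H](O2)[C@H]1C)C(=O)NC1=CC(=O)c2c(C(=O)OC(C)(C)C)c(OCOC)c(C)c(OCOC)c2C1=O | intermediate
41 | rifsaliniketal, 6-{[(2Z,4E,6S,7S,8R,9R,10R)-10-[(1S,3S,4R,5S)-1,4-dimethyl-2,8-dioxabicyclo[3.2.1]octan-3-yl]-7,9-dihydroxy-2,6,8-trimethylundeca-2,4-dienoyl]amino}-2,4-dihydroxy-3-methyl-5,8-dioxo-5,8-dihydronaphthalene-1-carboxylic acid | C/C(=C/C=C/[C@H](C)[C@H](O)[C@@H](C)[C@@H](O)[C@@H](C)[C@@H]1O[C@@]2(C)CC[C@H](O2)[C@H]1C)C(=O)NC1=CC(=O)c2c(C(=O)O)c(O)c(C)c(O)c2C1=O | target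

## Step count and least certain steps

Total: 28 steps. Longest linear sequence: 17 steps (19 → 20 → 22 → 23 → 24 → 25 → 26 → 27 → 29 → 30 → 31 → 33 → 35 → 36 → 38 → 39 → 40 → 41). The arene branch is 7 steps (1–7) and the C5–C10 ketone branch 4 steps (8–11).

Step 6 (key step). What may go wrong: metalation of the ring next to bromine by the excess amide base with loss of lithium bromide, consumption of 9 by enolisation, O- instead of C-acylation, or stalling at the monoanion of the Claisen product because the second deprotonation is slow. Fallback F0 (from 6, back at 11; no new compound is made): the two bond formations are separated. LiN(SiMe3)2, which is too weak to metalate the ring, effects the Claisen condensation with 9, and keto diester 10 is isolated. Ring closure is then run under equilibrating alkoxide conditions (NaOMe in MeOH, or KOt-Bu in t-BuOH, warm), in which the small equilibrium share of the C7 enolate cyclises onto the methyl ester and aromatisation pulls the equilibrium over to 11.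

Step 10. What may go wrong: insufficient facial discrimination, since the α-methyl centre of the aldehyde is the only control element and the anti-Felkin preference of a Z enolate is moderate. Fallback (from 15, back at 18): auxiliary control. The boron enolate of 21 and 15 give the Evans syn adduct (R)-4-benzyl-3-[(2R,3S,4S)-5-[(tert-butyldimethylsilyl)oxy]-3-hydroxy-2,4-dimethylpentanoyl]-1,3-oxazolidin-2-one F1. Transamination with MeNH(OMe)·HCl and AlMe3 gives the Weinreb amide (2R,3S,4S)-5-[(tert-butyldimethylsilyl)oxy]-3-hydroxy-N-methoxy-N,2,4-trimethylpentanamide F2. Silylation gives its triethylsilyl ether F3, and EtMgBr converts F3 into 18. This costs two more steps.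

Step 17. What may go wrong: poor facial selectivity in the double-stereodifferentiating aldol if the 12,13-syn β-silyloxy aldehyde opposes the preference of the enolate, or epimerisation of the aldehyde at C12 under the titanium conditions. Fallback (from 25 and 15, back at 29): C10 and C11 are set by an auxiliary and the order of the two ketone aldol reactions is reversed. The boron enolate of (S)-4-benzyl-3-propanoyl-1,3-oxazolidin-2-one, the enantiomer of 21, adds to 25 under the conditions of step 13 to give the Evans syn adduct (S)-4-benzyl-3-[3-hydroxy-2,4-dimethyl-7-(2-methyl-1,3-dioxolan-2-yl)-5-[(triethylsilyl)oxy]heptanoyl]-1,3-oxazolidin-2-one F4. Transamination with MeNH(OMe)·HCl and AlMe3 gives the Weinreb amide F5, silylation with TESOTf and 2,6-lutidine gives its bis(triethylsilyl) ether F6, and EtMgBr gives the ethyl ketone 4,6-dimethyl-9-(2-methyl-1,3-dioxolan-2-yl)-5,7-bis[(triethylsilyl)oxy]nonan-3-one F7. The chlorotitanium enolate of F7 (TiCl4, i-Pr2NEt, −78 °C) is then added to the small aldehyde 15, the best-precedented pairing for this enolate type, to give the C7-hydroxy ketone F8 with the 8,10-syn and 7,8-syn relationships. Reduction with Me4NBH(OAc)3, now directed by the C7 hydroxyl, gives the 7,9-diol F9, and the conditions of step 19 convert F9 into 29. Steps 10 and 11 fall away, so this costs two more steps.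

Step 21. What may go wrong: incomplete cleavage of the primary silyl ether at low temperature, or loss of a secondary silyl ether and epimerisation at C6 if the mixture is warmed too far. Fallback (from 30, back at 31): two separate operations. Selective methanolysis of the primary ether (pyridinium p-toluenesulfonate, MeOH/CH2Cl2, −10 °C) gives 6-Bic-2,4-dimethyl-3,5-bis[(triethylsilyl)oxy]heptan-1-ol F10, which is oxidised with Dess–Martin periodinane to 31.

Step 26. What may go wrong: slow coupling of the electron-rich, ortho-substituted bromide with the hindered conjugated amide, so that thermal Z to E isomerisation at C2=C3 or protodebromination competes. Fallback (from 12 and 36, back at 39): the nitrogen is put on the arene first. Amination of 12 with benzophenone imine (Pd2(dba)3, BINAP, Cs2CO3, toluene) gives the imine tert-butyl 6-[(diphenylmethylidene)amino]-5,8-dimethoxy-2,4-bis(methoxymethoxy)-3-methylnaphthalene-1-carboxylate F11. Transimination (NH2OH·HCl, NaOAc, MeOH) gives the amine tert-butyl 6-amino-5,8-dimethoxy-2,4-bis(methoxymethoxy)-3-methylnaphthalene-1-carboxylate F12, the same compound as A8. Acid 36 is converted under neutral conditions with 1-chloro-N,N,2-trimethylprop-1-en-1-amine into the acid chloride (2Z,4E)-10-Bic-2,6,8-trimethyl-7,9-bis[(triethylsilyl)oxy]undeca-2,4-dienoyl chloride F13, which acylates F12 in the presence of pyridine to give 39.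

## Further compounds

F0 | step 6 | none | none
F1 | step 10 | (R)-4-benzyl-3-[(2R,3S,4S)-5-[(tert-butyldimethylsilyl)oxy]-3-hydroxy-2,4-dimethylpentanoyl]-1,3-oxazolidin-2-one | O=C1OC[C@@H](Cc2ccccc2)N1C(=O)[C@H](C)[C@@H](O)[C@@H](C)CO[Si](C)(C)C(C)(C)C
F2 | step 10 | (2R,3S,4S)-5-[(tert-butyldimethylsilyl)oxy]-3-hydroxy-N-methoxy-N,2,4-trimethylpentanamide | CON(C)C(=O)[C@H](C)[C@@H](O)[C@@H](C)CO[Si](C)(C)C(C)(C)C
F3 | step 10 | (2R,3S,4S)-5-[(tert-butyldimethylsilyl)oxy]-N-methoxy-N,2,4-trimethyl-3-[(triethylsilyl)oxy]pentanamide | CON(C)C(=O)[C@H](C)[C@@H](O[Si](CC)(CC)CC)[C@@H](C)CO[Si](C)(C)C(C)(C)C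
F4 | step 17 | (S)-4-benzyl-3-[3-hydroxy-2,4-dimethyl-7-(2-methyl-1,3-dioxolan-2-yl)-5-[(triethylsilyl)oxy]heptanoyl]-1,3-oxazolidin-2-one (centres C10–C13 as in 41) | O=C1OC[C@H](Cc2ccccc2)N1C(=O)[C@@H](C)[C@H](O)[C@H](C)[C@@H](O[Si](CC)(CC)CC)CCC1(C)OCCO1
F5 | step 17 | 3-hydroxy-N-methoxy-N,2,4-trimethyl-7-(2-methyl-1,3-dioxolan-2-yl)-5-[(triethylsilyl)oxy]heptanamide (centres C10–C13 as in 41) | CON(C)C(=O)[C@@H](C)[C@H](O)[C@H](C)[C@@H](O[Si](CC)(CC)CC)CCC1(C)OCCO1
F6 | step 17 | N-methoxy-N,2,4-trimethyl-7-(2-methyl-1,3-dioxolan-2-yl)-3,5-bis[(triethylsilyl)oxy]heptanamide (centres C10–C13 as in 41) | CON(C)C(=O)[C@@H](C)[C@H](O[Si](CC)(CC)CC)[C@H](C)[C@@H](O[Si](CC)(CC)CC)CCC1(C)OCCO1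
F7 | step 17 | 4,6-dimethyl-9-(2-methyl-1,3-dioxolan-2-yl)-5,7-bis[(triethylsilyl)oxy]nonan-3-one (centres C10–C13 as in 41) | CCC(=O)[C@@H](C)[C@H](O[Si](CC)(CC)CC)[C@H](C)[C@@H](O[Si](CC)(CC)CC)CCC1(C)OCCO1
F8 | step 17 | 1-[(tert-butyldimethylsilyl)oxy]-3-hydroxy-2,4,6,8-tetramethyl-11-(2-methyl-1,3-dioxolan-2-yl)-7,9-bis[(triethylsilyl)oxy]undecan-5-one (centres as in 41) | CC(C)(C)[Si](C)(C)OC[C@H](C)[C@H](O)[C@@H](C)C(=O)[C@@H](C)[C@H](O[Si](CC)(CC)CC)[C@H](C)[C@@H](O[Si](CC)(CC)CC)CCC1(C)OCCO1
F9 | step 17 | 1-[(tert-butyldimethylsilyl)oxy]-2,4,6,8-tetramethyl-11-(2-methyl-1,3-dioxolan-2-yl)-7,9-bis[(triethylsilyl)oxy]undecane-3,5-diol (centres as in 41) | CC(C)(C)[Si](C)(C)OC[C@H](C)[C@H](O)[C@@H](C)[C@@H](O)[C@@H](C)[C@H](O[Si](CC)(CC)CC)[C@H](C)[C@@H](O[Si](CC)(CC)CC)CCC1(C)OCCO1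
F10 | step 21 | 6-[(1S,3R,4R,5S)-1,4-dimethyl-2,8-dioxabicyclo[3.2.1]octan-3-yl]-2,4-dimethyl-3,5-bis[(triethylsilyl)oxy]heptan-1-ol (centres as in 41) | OC[C@H](C)[C@H](O[Si](CC)(CC)CC)[C@@H](C)[C@@H](O[Si](CC)(CC)CC)[C@@H](C)[C@@H]1O[C@@]2(C)CC[C@H](O2)[C@H]1C
F11 | step 26 | tert-butyl 6-[(diphenylmethylidene)amino]-5,8-dimethoxy-2,4-bis(methoxymethoxy)-3-methylnaphthalene-1-carboxylate | COCOc1c(C)c(OCOC)c2c(OC)c(N=C(c3ccccc3)c3ccccc3)cc(OC)c2c1C(=O)OC(C)(C)C
F12 | step 26 | tert-butyl 6-amino-5,8-dimethoxy-2,4-bis(methoxymethoxy)-3-methylnaphthalene-1-carboxylate | COCOc1c(C)c(OCOC)c2c(OC)c(N)cc(OC)c2c1C(=O)OC(C)(C)C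
F13 | step 26 | (2Z,4E)-10-[(1S,3R,4R,5S)-1,4-dimethyl-2,8-dioxabicyclo[3.2.1]octan-3-yl]-2,6,8-trimethyl-7,9-bis[(triethylsilyl)oxy]undeca-2,4-dienoyl chloride (centres as in 41) | C/C(=C/C=C/[C@H](C)[C@H](O[Si](CC)(CC)CC)[C@@H](C)[C@@H](O[Si](CC)(CC)CC)[C@@H](C)[C@@H]1O[C@@]2(C)CC[C@H](O2)[C@H]1C)C(Cl)=O
A1 | alternative 1 | (3S,4S,6S,7S)-3,5,7-trimethylnona-1,8-diene-4,6-diol | C=C[C@H](C)[C@H](O)[C@@H](C)[C@@H](O)[C@@H](C)C=C
A2 | alternative 1 | 2-methylpropane-1,3-diol | CC(CO)CO
A3 | alternative 1 | but-3-en-2-yl acetate (racemic) | CC(OC(C)=O)C=C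
A4 | alternative 2 | 3-methyl-5,6-dihydro-2H-pyran-2-one bearing the bis(triethylsilyl)-protected C6–C17 chain on the ring carbon that is chain C5 (C5 configuration open; other centres as in 41) | CC1=CCC(OC1=O)[C@H](C)[C@H](O[Si](CC)(CC)CC)[C@@H](C)[C@@H](O[Si](CC)(CC)CC)[C@@H](C)[C@@H]1O[C@@]2(C)CC[C@H](O2)[C@H]1C
A5 | alternative 2 | 2-methylprop-2-enoate of the C5 homoallylic alcohol obtained by allylation of 31 (C5 configuration open; other centres as in 41) | C=C(C)C(=O)OC(CC=C)[C@H](C)[C@H](O[Si](CC)(CC)CC)[C@@H](C)[C@@H](O[Si](CC)(CC)CC)[C@@H](C)[C@@H]1O[C@@]2(C)CC[C@H](O2)[C@H]1C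
A6 | alternative 3 | tert-butyl 6-{[(2Z,4E)-10-[(1S,3S,4R,5S)-1,4-dimethyl-2,8-dioxabicyclo[3.2.1]octan-3-yl]-7,9-dihydroxy-2,6,8-trimethylundeca-2,4-dienoyl]amino}-5,8-dimethoxy-2,4-bis(methoxymethoxy)-3-methylnaphthalene-1-carboxylate (centres as in 41) | C/C(=C/C=C/[C@H](C)[C@H](O)[C@@H](C)[C@@H](O)[C@@H](C)[C@@H]1O[C@@]2(C)CC[C@H](O2)[C@H]1C)C(=O)Nc1cc(OC)c2c(C(=O)OC(C)(C)C)c(OCOC)c(C)c(OCOC)c2c1OC
A7 | alternative 3 | (2Z,4E)-2-iodo diene: the C2–C17 chain of 41 with free 7,9-diol and iodine on C2 in place of the carboxamide (centres as in 41) | C/C(I)=C/C=C/[C@H](C)[C@H](O)[C@@H](C)[C@@H](O)[C@@H](C)[C@@H]1O[C@@]2(C)CC[C@H](O2)[C@H]1C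
A8 | alternative 3 | tert-butyl 6-amino-5,8-dimethoxy-2,4-bis(methoxymethoxy)-3-methylnaphthalene-1-carboxylate | COCOc1c(C)c(OCOC)c2c(OC)c(N)cc(OC)c2c1C(=O)OC(C)(C)C
A9 | alternative 3 | carbon monoxide | [C-]#[O+]
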